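- The delta run, made earlier, showed the target already falling, from 27.4% at 10.0 h to 19.3% at 40.0 h, so for the new flask I opened a ledger on the reagent.

| setting | delta | flask |
|---|---|---|
| starting material | 0.30 M | 0.30 M |
| reagent | 0.33 M | 0.330 M |
| second substrate | 1.2 M | 0.600 M |
| third substrate | 1.5 M | 1.50 M |
| remark | run made earlier |  |
| time |  | 15 d |

delta run (percent of the starting material charged)

| time / h | target / % |
|---|---|
| 10.0 | 27.4 |
| 20.0 | 26.2 |
| 25.0 | 25.0 |
| 40.0 | 19.3 |

(readings scatter by 0.3 percentage points)

1. time up to 15 d at which target stands highest
2. the amount of target, in percent of the starting material charged, at that time



- I carried one quantity, 1.10 moles of reagent per mole of starting material charged, the cover C, which was the same in the delta run.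
- I supposed that each target holds one reagent, so the target standing at the first delta reading held 0.0822 M of reagent, and the other 0.248 M of that run's charge was not in the target standing at that time.
- I further supposed that the second and third substrates also draw on the reagent, which would make them the other two entries in the ledger.
- The new flask held half the second substrate of the delta run, 2.00 rather than 4.00 moles per mole of starting material, so with C unchanged I expected more reagent to reach the starting material and a peak above the delta readings.
- The forecast gave 26% at 0.7 d, holding that “The height should stay similar”, whereas my ledger pointed upward without giving a figure.
- The flask gave 32.7% at 0.613 d.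

    starting material + reagent → target (k = 7.95 × 10⁻⁵ /M/s)
    second substrate + reagent → second product (k = 2.11 × 10⁻⁵ /M/s)
    third substrate + reagent → third product (k = 1.08 × 10⁻⁵ /M/s)
    starting material + target → side product (k = 2.29 × 10⁻⁵ /M/s)
    target → over-reaction product (k = 6.43 × 10⁻⁷ /s)

- In this flask the reagent, the limiting reagent, stood at 0% at 15.0 d, and the books closed there: of C = 1.10, second product took 0.288 and third product 0.382, leaving 0.430 booked to the starting material. The neighbour flask charged with 1.3 M of reagent had C = 4.33. At 15.0 d, with its reagent at 0%, its second product held 1.31 and its third product 2.10, leaving 0.929 booked to the starting material, and 0.0105% of its starting material remained. The target in that neighbour flask reached 82.4%.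

The runs come from a simulation with made-up constants; noise was put on by code.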